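The earlier runs and the new flask stem from a simulated flask from invented constants; noise was put on by code.

In a one-step world each electrophile takes one nucleophile, and the end of a flask can be read from its charge.

all flasks: electrophile 0.20 M

| charge | nucleophile | free base | remark | time |
|---|---|---|---|---|
| cedar | 0.26 M | 0.30 M | run made earlier |  |
| maple | 0.26 M | 1.2 M | run made earlier |  |
| oak | 0.52 M | 0.60 M | run made earlier |  |
| flask | 0.260 M | 0.600 M |  | 15 h |

- cedar (time / h: electrophile / %, target / %): 1.33: 26.5, 74.1; 2.00: 24.3, 75.7; 3.00: 22.0, 77.4; 5.00: 18.7, 81.7; 10.0: 11.7, 89.1; 15.0: 6.3, 94.4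
- maple (time / h: electrophile / %, target / %): 1.33: 26.3, 73.9; 2.00: 24.3, 76.3; 3.00: 21.9, 77.9; 5.00: 18.6, 81.7; 10.0: 11.4, 88.4; 15.0: 5.7, 94.1
- oak (time / h: electrophile / %, target / %): 3.00: 0, 99.8; 6.00: 0, 99.6; 10.0: 0, 99.9; 12.0: 0.2, 100.2; 15.0: 0.3, 100.2

(each reading ± 0.3 percentage points)

- part of the electrophile that has reacted at 15 h
- share of the unused nucleophile that is free and not bound as protonated nucleophile, at 15 h

- the numbers in the tables scatter with a standard deviation of 0.3 percentage points
- the earlier runs do not show how much of nucleophile is bound; that part of a forecast is a guess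

In the flask, nucleophile charged over electrophile charged is 1.30, the nucleophile ratio. Above one, it leaves complete reaction as the upper bound. Suppose each turn also ties a second nucleophile as protonated nucleophile; reaction then stalls at half the ratio:

lower bound = 65.0 %, upper bound = 100 %

Cedar has the same ratio and stands above that lower bound at its first reading, 73.5 % reacted at 1.33 h, so in cedar not every turn has tied up a second nucleophile. The free base of the flask, 0.600 M, lies between those of cedar and maple, which reach 93.7 % and 94.3 % at 15 h. My own bracket narrows to these two readings. It leaves a reserve, ratio minus reacted fraction, near 0.363, but the runs do not show how that reserve divides.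

The forecast says 94.1 % (93.3 % to 94.9 %), which lies inside the bracket, and 20 % free (8 % to 40 %): “This is a rough estimate.”

The flask gives 94.0 % reacted and 1.77 % free, which is less than the forecast's low end.

    electrophile + nucleophile → acid set free + target (k = 0.0310 L mol⁻¹ s⁻¹)
    nucleophile + acid set free ⇌ protonated nucleophile, settled at all times (K = 5500 L mol⁻¹)
    acid set free + free base ⇌ salt of the base, settled at all times (K = 24.0 L mol⁻¹)
    2 free base → homo dimer (k = 0.00420 L mol⁻¹ s⁻¹)
    acid set free → by-product carried off (k = 1.20 × 10⁻⁴ s⁻¹)

At 15 h the reserve of the flask is 0.360 of the electrophile charge, and protonated nucleophile amounts to 0.353 of that same charge. By 1.50 h the coupling had 79 % of its turnover behind it, with nucleophile at 0.384 % of its charge and 3.70 % of the free base left free. Protonated nucleophile then fell from 0.110 M to 0.0706 M, while by-product carried off rose from 0.00768 M to 0.107 M.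

In a neighbouring flask, with 0.50 M of electrophile, the ratio is 0.520, so nucleophile is the limiting reagent and the bracket runs from 26.0 % to 52.0 %. That flask gives 50.5 %.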